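**Structural features**

The target is a 2,3,5,6-tetrahydropyrano[3,4-b]pyran-4,8-dione (numbering O1, C2, C3, C4, C4a, C5, C6, O7, C8, C8a): ring B is a 2,3-dihydro-4H-pyran-4-one (O1–C2–C3–C4(=O)–C4a=C8a) and ring A an α,β-unsaturated δ-lactone (C4a–C5–C6–O7–C8(=O)–C8a), fused through the tetrasubstituted C4a=C8a bond. That bond is a push–pull alkene: C8a carries O1 and the lactone carbonyl C8, C4a carries the ketone C4 and the C5 methylene, so O1–C8a=C4a–C4=O is a vinylogous ester and C8/C8a are the two carbons of an α-keto acid. There are two stereocentres, C2 (S, n-heptyl) and C6 (R, n-decyl), each an O–CH(n-alkyl)–CH2 unit; they lie five bonds apart across the flat core, so neither can direct the other. C6 is a robust secondary carbinol ester, but C2 is fragile: O1 is β to C4=O and is the enolate oxygen of a 1,2-dicarbonyl unit, so enolisation at C3 under base can open ring B by retro-oxa-Michael reaction and scramble C2, and strong base can also open ring A by vinylogous elimination through C5. The real difficulty is therefore the regiochemically correct, fully substituted C4a=C8a core and a late, irreversible, reagent-controlled way to set the isolated C2 centre. The key step exploits that C2 is the β-carbon of the C4 enone and the only carbon of ring B that bears a chain: in the 2,3-dehydro compound ring B is a planar 4-pyranone whose C2–H is its only unsubstituted electrophilic position, so the C2–C1′ bond to the heptyl chain and the C2 configuration can be created together by a catalytic enantioselective 1,4-addition.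

**Logic of the disconnections**

14 ⇒ 11 + 12. Bond cut: C2–C1′ (ring B to the heptyl chain), with the C2=C3 double bond restored in the precursor. C2 is β to the C4 carbonyl, so the chain can arrive as a nucleophile. The cut removes the fragile stereocentre and leaves ring B planar, so 11 has one stereocentre (C6) and 12 is commercial. In one sentence, the route is the enantioselective copper-catalysed 1,4-addition of 12 to C2 of 11. Demand on the forward step: attack at C2 and not at C8a, C8 or C4, face selection by the catalyst alone, and a quench of 13 that does not open ring B.

11 ⇒ 7 + 8. Bonds cut: C4a–C8a, O7–C8 and O1–C2. Both rings fall away in one operation. C8 and C8a are the two carbons of 8. In 7 the only enolisable carbon is C4a, which fixes the regiochemistry of the C–C bond, and C2 already carries a leaving group for the closure of ring B. Demand: O7 must be acylated first (9) so that C–C bond formation closes ring A (10) and O7 cannot add to the C8a ketone; the acid stage must then close ring B.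

7 ⇒ 5 + 6. Bond cut: C2=C3. C2 is brought in as a one-carbon electrophile at the methyl group of 5, which at the same time blocks that side of the ketone against enolisation in the next step. Demand: condensation at the methyl group (C3) and not at the methylene (C4a), in the presence of the free C6 hydroxyl.

5 ⇒ 1 + 2. Bond cut: C4a–C5. The C6 stereocentre comes intact from 1, and 2 supplies C3–C4–C4a with a nucleophilic terminus (as 3). Demand: attack at the terminal epoxide carbon only, so that the C6–O bond is never broken, and hydrolysis of 4 without dehydration.

**Other disconnections considered**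

Alternative 1: (the first that comes to mind) cut O1–C8a. The forward key step would be an acid-mediated cyclodehydration, the C2 hydroxyl adding 6-exo to the C8a carbonyl of the hydroxy tricarbonyl compound A1, (R)-6-decyl-3-hydroxy-4-[(S)-3-hydroxydecanoyl]-5,6-dihydro-2H-pyran-2-one, with loss of water. A1 must carry the C2 carbinol through its own synthesis. It would come from 5 by an acetate-type aldol at C3 with an unbranched aldehyde, a weak case for enantiocontrol. Protection, an oxalate Claisen with 8 and deprotection would follow; that Claisen is regiochemically ambiguous (C3 or C4a) and the C3 enolate can eliminate the C2 oxygen. This is about twice the step count of the chosen plan, which never exposes a C2–O bond to enolate chemistry and sets C2 in the last step.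

Alternative 2: cut C2–C3 and O1–C8a. The forward key step would be a chiral Lewis acid-catalysed hetero-Diels–Alder reaction (or its stepwise Mukaiyama aldol/cyclisation form) of the siloxy diene A2, (R)-6-decyl-3-methoxy-4-[1-(trimethylsilyloxy)ethenyl]-5,6-dihydro-2H-pyran-2-one, with octanal A3, followed by loss of methanol. The diene terminus C8a is tetrasubstituted and carries the electron-withdrawing C8 carbonyl, so a concerted cycloaddition is disfavoured, and the stepwise aldol with an enolisable unbranched aldehyde is again a weak case for enantiocontrol. A2 also needs the 4-acetyl lactone (Dieckmann closure with a methyl/methylene regiochemistry problem), O-methylation and silyl enol ether formation, at least three steps more than the chosen plan.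

Alternative 3: remove O7, contracting ring A to a cyclopentenone. The forward key step would be a Baeyer–Villiger monooxygenase inserting oxygen between the ring ketone and C6 of the carbocyclic diketone A4, (2S)-6-decyl-2-heptyl-2,3,5,6-tetrahydrocyclopenta[b]pyran-4,7-dione (C6 epimers), in principle with dynamic kinetic resolution at the enolisable C6. A4 requires a five-membered carbocycle built by C–C bond formation that has no counterpart in the target, so the precursor is no simpler. The choice of migrating group (sec-alkyl C6 against vinylic C7a) and the acceptance of a C25 lipophilic substrate by the enzyme cannot be argued from close analogy. The chosen plan takes C6 from 1 at no cost in steps.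

Key step: step 4

Assumption: (R)-2-decyloxirane 1 is taken as a commercial single enantiomer (it is also the product of hydrolytic kinetic resolution of the racemate); atom labels (C2, C4a, O7 and so on) refer to the target numbering in all intermediates.

Step 1
Reactants: 1 (R)-2-decyloxirane; 2 acetone N,N-dimethylhydrazone
Product: 5 (R)-5-hydroxypentadecan-2-one, via lithio aza-enolate 3 (not isolated), via hydrazone alcohol 4 (not isolated)
Conditions: 2 (1.2 equiv), n-BuLi, THF, −78 → 0 °C; 1, 0 °C → rt; then 2 M HCl/Et2O (two-phase), rt
Reagents that add atoms: water (O)
Why: Alkylation of a metalated N,N-dimethylhydrazone with a terminal epoxide: aza-enolate 3 attacks the unsubstituted epoxide carbon (SN2), so the C–O bond at the stereocentre is not touched and C6 stays R; two-phase acid hydrolysis of 4 returns the ketone (in equilibrium with its five-ring hemiketal).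

Step 2
Reactants: 5 (R)-5-hydroxypentadecan-2-one; 6 N,N-dimethylformamide dimethyl acetal
Product: 7 (R,E)-1-(dimethylamino)-6-hydroxyhexadec-1-en-3-one
Conditions: 6 (3 equiv), toluene, 100 °C (MeOH distilled off); aq. work-up
Reagents that add atoms: none
Why: Enaminone formation from a methyl ketone and an amide acetal: condensation takes place at the less hindered methyl group (target C3) and gives the E-vinylogous amide; acetal exchange at the C6 hydroxyl is reversed on aqueous work-up and the stereocentre is not involved.

Step 3
Reactants: 7 (R,E)-1-(dimethylamino)-6-hydroxyhexadec-1-en-3-one; 8 dimethyl oxalate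
Product: 11 (R)-6-decyl-5,6-dihydro-4H,8H-pyrano[3,4-b]pyran-4,8-dione, via mixed oxalate 9 (not isolated), via enaminone hydroxylactone 10 (not isolated)
Conditions: LiHMDS (1.05 equiv), THF, −78 °C; 8 (1.1 equiv), −78 → 0 °C; LiHMDS (2.1 equiv), −78 → 0 °C; then 2 M HCl, THF, rt
Reagents that add atoms: none
Why: Claisen condensation of an enaminone α′-enolate with an oxalate ester followed by acid closure is the established entry to 4-oxo-4H-pyran-2-carboxylates; here O7 is transesterified first (9), so the C4a–C8a bond forms as a Dieckmann-type 6-exo-trig closure at the only enolisable carbon and gives ring A (10). Acid then lets the C8a enol oxygen add to C2 (6-endo-trig) and expel dimethylamine to give the 4-pyranone ring B; C6 is a spectator.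

Step 4
Reactants: 11 (R)-6-decyl-5,6-dihydro-4H,8H-pyrano[3,4-b]pyran-4,8-dione; 12 n-heptylmagnesium bromide
Product: 14 (2S,6R)-6-decyl-2-heptyl-2,3,5,6-tetrahydro-4H,8H-pyrano[3,4-b]pyran-4,8-dione, via magnesium enolate 13 (not isolated)
Conditions: CuBr·SMe2 (5 mol %), Josiphos-type ferrocenyl diphosphine (6 mol %, enantiomer chosen for Si-face delivery at C2), 12 (1.5 equiv, slow addition), CH2Cl2, −78 °C; then 1 M HCl, −78 °C → rt
Reagents that add atoms: none
Why: Copper-catalysed asymmetric conjugate addition of a Grignard reagent to a 4-pyranone; the closest known case is the addition of alkylmagnesium bromides to chromones to give 2-alkylchroman-4-ones, and 11 is the analogue in which the benzo ring is replaced by lactone ring A. Transmetalation gives a chiral bisphosphine–alkylcopper/magnesium species that binds the C2=C3 π-bond while magnesium activates the C4 oxygen; oxidative addition to a C2-bound Cu(III) σ-complex and reductive elimination form C2–C1′ and leave the magnesium dienolate 13, which is protonated at C3 on cold acidic quench. No ring is closed; the new stereocentre C2 is controlled by the ligand alone (delivery to the Si face of C2, O1 > C3 > H, gives 2S), because C6 sits five bonds away on the far side of the planar core and cannot bias either face. Site selectivity: C2 is the only unsubstituted β-position of the C4 enone, the other β-carbon C8a is fully substituted and at the ring fusion, and C4a is α to C4, so cuprate addition elsewhere is not expected. Chemoselectivity against 1,2-addition at C8 or C4 rests on slow addition of 12 at −78 °C in CH2Cl2, where the uncatalysed Grignard pathway is slow. The C–C bond is formed irreversibly, and in 13 the O1–C2 bond lies close to the plane of the C3=C4 enolate, so E1cB opening of ring B (the process that could scramble C2) is stereoelectronically slow at −78 °C. The acidic quench avoids a free basic enolate on warming.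

**Compound list**

1 | (R)-2-decyloxirane [(R)-1,2-epoxydodecane] | CCCCCCCCCC[C@@H]1CO1 | starting material
2 | acetone N,N-dimethylhydrazone | CC(C)=NN(C)C | starting material
3 | lithio aza-enolate of 2 (not isolated) | [Li]CC(C)=NN(C)C | intermediate
4 | (R)-2-(2,2-dimethylhydrazinylidene)pentadecan-5-ol, hydrazone alcohol (not isolated) | CCCCCCCCCC[C@@H](O)CCC(C)=NN(C)C | intermediate
5 | (R)-5-hydroxypentadecan-2-one | CCCCCCCCCC[C@@H](O)CCC(C)=O | intermediate
6 | N,N-dimethylformamide dimethyl acetal | COC(OC)N(C)C | starting material
7 | (R,E)-1-(dimethylamino)-6-hydroxyhexadec-1-en-3-one | CCCCCCCCCC[C@@H](O)CCC(=O)/C=C/N(C)C | intermediate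
8 | dimethyl oxalate | COC(=O)C(=O)OC | starting material
9 | methyl (R,E)-1-(dimethylamino)-3-oxohexadec-1-en-6-yl oxalate, mixed oxalate (not isolated) | CCCCCCCCCC[C@@H](OC(=O)C(=O)OC)CCC(=O)/C=C/N(C)C | intermediate
10 | (R)-6-decyl-4-[(E)-3-(dimethylamino)prop-2-enoyl]-3-hydroxy-5,6-dihydro-2H-pyran-2-one, enaminone hydroxylactone (not isolated) | CCCCCCCCCC[C@@H]1CC(C(=O)/C=C/N(C)C)=C(O)C(=O)O1 | intermediate
11 | (R)-6-decyl-5,6-dihydro-4H,8H-pyrano[3,4-b]pyran-4,8-dione | CCCCCCCCCC[C@@H]1CC2=C(OC=CC2=O)C(=O)O1 | intermediate
12 | n-heptylmagnesium bromide | CCCCCCC[Mg]Br | starting material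
13 | bromomagnesium C3=C4 enolate of 14 (not isolated) | CCCCCCCCCC[C@@H]1CC2=C(O[C@@H](CCCCCCC)C=C2O[Mg]Br)C(=O)O1 | intermediate
14 | (2S,6R)-6-decyl-2-heptyl-2,3,5,6-tetrahydro-4H,8H-pyrano[3,4-b]pyran-4,8-dione | CCCCCCCCCC[C@@H]1CC2=C(O[C@@H](CCCCCCC)CC2=O)C(=O)O1 | target

**Step count and risk**

Total step count: 4. Longest linear sequence: 4 steps (1 → 5 → 7 → 11 → 14).

Step 4 (key step). The most likely failures are competing uncatalysed 1,2-addition of the Grignard reagent to the lactone carbonyl C8 (or to C4), because the pyranone is a poor Michael acceptor, and insufficient facial discrimination at C2, because the substrate offers the catalyst no second binding point near C2. Opening of ring B from enolate 13 on warming would erode C2 as well. The fallback changes the bond that sets C2 from C–C to O–C. It sets out from 7: two equivalents of 12 (the first consumed by the hydroxyl) add to the enaminone and expel dimethylamide to give (R,E)-13-hydroxytricos-8-en-10-one F1. The oxalate annulation of step 3 (LiHMDS, 8, cold acidic quench) then gives (R)-6-decyl-4-[(E)-dec-2-enoyl]-3-hydroxy-5,6-dihydro-2H-pyran-2-one F2. A bifunctional cinchona-derived thiourea catalyst closes ring B by enantioselective 6-endo-trig oxa-Michael addition of the C8a enol oxygen to the enone, which returns to the route at 14.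

Step 3. The most likely failure is loss of the intended order of events: if C-acylation at C4a precedes acylation of O7, or lactonisation is incomplete, the free hydroxyl adds to the C8a ketone in the acid stage and dehydrates to a dihydrofuran instead of closing ring A. Incomplete α′-deprotonation of the vinylogous amide is the second concern. The fallback builds ring B first and ring A last. It sets out from 7: silylation (TBSCl, imidazole) gives (R,E)-6-[(tert-butyldimethylsilyl)oxy]-1-(dimethylamino)hexadec-1-en-3-one F3. LiHMDS and 8, then trifluoroacetic acid, give methyl 3-[(R)-2-[(tert-butyldimethylsilyl)oxy]dodecyl]-4-oxo-4H-pyran-2-carboxylate F4. HF·pyridine followed by TsOH in warm toluene removes the silyl group and closes the lactone, which returns to the route at 11.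

Step 2. The most likely failure is engagement of the free C6 hydroxyl by the amide acetal (activation as a formamidinium ether followed by elimination or substitution), together with slow condensation of an unactivated aliphatic methyl ketone. The fallback ties O7 up in ring A before the one-carbon unit is introduced. It sets out from 5: methyl chlorooxoacetate and pyridine give methyl (R)-2-oxopentadecan-5-yl oxalate F5. LiHMDS at high dilution, with enolate equilibration, should funnel through the six-ring Dieckmann closure at C4a to (R)-4-acetyl-6-decyl-3-hydroxy-5,6-dihydro-2H-pyran-2-one F6. Amide acetal 6 then condenses on the acetyl group, now activated as part of a β-dicarbonyl system, to give 10, and acid closes ring B, which returns to the route at 11.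

Step 1. The most likely failure is sluggish opening of the epoxide by the aza-enolate, or dehydration of the γ-hydroxy ketone to a dihydrofuran during hydrazone hydrolysis. The fallback replaces the three-carbon nucleophile by an allyl unit and a later oxidation. It sets out from 1: allylmagnesium bromide with catalytic CuI gives (R)-pentadec-1-en-5-ol F7, and Wacker oxidation (PdCl2, CuCl, O2, DMF/H2O) converts the terminal alkene into the methyl ketone, which returns to the route at 5.

**Further compounds**

F1 | step 4 | (R,E)-13-hydroxytricos-8-en-10-one | CCCCCCCCCC[C@@H](O)CCC(=O)/C=C/CCCCCCC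
F2 | step 4 | (R)-6-decyl-4-[(E)-dec-2-enoyl]-3-hydroxy-5,6-dihydro-2H-pyran-2-one | CCCCCCCCCC[C@@H]1CC(C(=O)/C=C/CCCCCCC)=C(O)C(=O)O1
F3 | step 3 | (R,E)-6-[(tert-butyldimethylsilyl)oxy]-1-(dimethylamino)hexadec-1-en-3-one | CCCCCCCCCC[C@@H](O[Si](C)(C)C(C)(C)C)CCC(=O)/C=C/N(C)C
F4 | step 3 | methyl 3-[(R)-2-[(tert-butyldimethylsilyl)oxy]dodecyl]-4-oxo-4H-pyran-2-carboxylate | CCCCCCCCCC[C@@H](O[Si](C)(C)C(C)(C)C)CC1=C(C(=O)OC)OC=CC1=O
F5 | step 2 | methyl (R)-2-oxopentadecan-5-yl oxalate | CCCCCCCCCC[C@@H](OC(=O)C(=O)OC)CCC(C)=O
F6 | step 2 | (R)-4-acetyl-6-decyl-3-hydroxy-5,6-dihydro-2H-pyran-2-one | CCCCCCCCCC[C@@H]1CC(C(C)=O)=C(O)C(=O)O1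
F7 | step 1 | (R)-pentadec-1-en-5-ol | CCCCCCCCCC[C@@H](O)CCC=C
A1 | alternative 1 | (R)-6-decyl-3-hydroxy-4-[(S)-3-hydroxydecanoyl]-5,6-dihydro-2H-pyran-2-one | CCCCCCCCCC[C@@H]1CC(C(=O)C[C@@H](O)CCCCCCC)=C(O)C(=O)O1
A2 | alternative 2 | (R)-6-decyl-3-methoxy-4-[1-(trimethylsilyloxy)ethenyl]-5,6-dihydro-2H-pyran-2-one | CCCCCCCCCC[C@@H]1CC(C(=C)O[Si](C)(C)C)=C(OC)C(=O)O1
A3 | alternative 2 | octanal | CCCCCCCC=O
A4 | alternative 3 | (2S)-6-decyl-2-heptyl-2,3,5,6-tetrahydrocyclopenta[b]pyran-4,7-dione (C6 epimers) | CCCCCCCCCCC1CC2=C(O[C@@H](CCCCCCC)CC2=O)C1=O
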